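**Retrosynthetic overview**

1. Target 17 comes from Markovnikov hydration of the isopropenyl group of 15 (C3′–OH), which comes from MOM removal and O‑acylation of alcohol 12. The two side‑chain oxygens are differentiated from the C–C bond‑forming step onwards.
2. Key disconnection C1′–C2′, a bond between two oxygen‑bearing carbons. Aldehyde 5 supplies C1′. The partner is α‑lithiated methallyl MOM ether 8, an oxygen‑substituted allyl anion whose O‑bearing carbon C2′ reacts as the nucleophile (an α‑alkoxy carbanion, d1 umpolung).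
3. The anion is delivered as the chiral (Z)‑γ‑alkoxyallylborane 10, so both stereocentres (syn, C1′ R) are set in that one step.
4. Aldehyde 5 comes from Pd formylation of bromocoumarin 4, made from salicylaldehyde 2.
5. Rings: the benzene ring is bought (1). The pyranone ring is the only ring formed (step 2), before the side chain is built.

Notation: C1′ is the benzylic side‑chain carbon, then C2′ and C3′. Ipc is the isopinocampheyl group derived from (+)‑α‑pinene. The target is (1′R,2′S), the syn‑1′,2′‑dioxygenated isomer.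

**Route**

Step 1
Reactants: 1 2-hydroxy-4-methoxybenzaldehyde
Product: 2 5-bromo-2-hydroxy-4-methoxybenzaldehyde
Conditions: NBS (1.05 eq), MeCN, 0 °C → rt
Reagents that add atoms: N-bromosuccinimide, O=C1CCC(=O)N1Br
Why: Electrophilic aromatic bromination goes to C5, para to OH and ortho to OMe, the activated position that is not flanked by two substituents.

Step 2
Reactants: 2 5-bromo-2-hydroxy-4-methoxybenzaldehyde
Product: 4 6-bromo-7-methoxy-2H-chromen-2-one, via hydroxycinnamate 3 (not isolated)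
Conditions: Ph3P=CHCO2Et (1.2 eq), PhNEt2, reflux (ca. 215 °C), 4 h
Reagents that add atoms: (ethoxycarbonylmethylene)triphenylphosphorane, CCOC(=O)C=P(c1ccccc1)(c1ccccc1)c1ccccc1
Why: Wittig olefination of the salicylaldehyde, then thermal E/Z equilibration and lactonisation of the Z ester, closes the pyranone ring (coumarin annulation).

Step 3
Reactants: 4 6-bromo-7-methoxy-2H-chromen-2-one
Product: 5 7-methoxy-2-oxo-2H-chromene-6-carbaldehyde
Conditions: Pd(OAc)2 (1 mol%), BuPAd2 (3 mol%), TMEDA (0.75 eq), CO/H2 (1:1, 5 bar), toluene, 100 °C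
Reagents that add atoms: carbon monoxide, [C-]#[O+]
Why: Palladium-catalysed reductive carbonylation (formylation) of the aryl bromide by oxidative addition, CO insertion and hydrogenolysis of the acyl–Pd bond should leave the lactone and the conjugated C3=C4 bond alone.

Step 4
Reactants: 6 2-methylprop-2-en-1-ol
Product: 7 3-(methoxymethoxy)-2-methylprop-1-ene
Conditions: MOMCl (1.2 eq), iPr2NEt (1.5 eq), CH2Cl2, 0 °C → rt; distil
Reagents that add atoms: chloromethyl methyl ether, COCCl
Why: O-Alkylation (MOM ether formation) gives an allyl ether whose acetal oxygens later direct and stabilise α-lithiation.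

Step 5
Reactants: 5 7-methoxy-2-oxo-2H-chromene-6-carbaldehyde; 7 3-(methoxymethoxy)-2-methylprop-1-ene
Product: 12 6-[(1R,2R)-1-hydroxy-2-(methoxymethoxy)-3-methylbut-3-en-1-yl]-7-methoxy-2H-chromen-2-one, via allyllithium 8 (not isolated), via borate complex 9 (not isolated), via allylborane 10 (not isolated), via borinate ester 11 (not isolated)
Conditions: 7 (1.6 eq), s-BuLi (1.5 eq), THF, −78 °C; (−)-Ipc2BOMe [from (+)-α-pinene] (1.5 eq), −78 °C; BF3·OEt2 (2 eq), −78 °C; then 5 (1 eq), −78 °C, 4 h; HOCH2CH2NH2, 0 °C → rt, filter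
Reagents that add atoms: none
Why: Brown asymmetric γ-alkoxyallylboration (here with the 2-methyl homologue of the reagent, an extrapolation) in which the oxygen-substituted allyl anion 8 serves as a reversed-polarity α-alkoxy carbanion, so that the O-bearing carbon C2′ bonds as the nucleophile to the aldehyde carbon C1′ through a closed chair transition state; the Z enol-ether geometry of 10 fixes the syn (1′R,2′R) relationship and the (+)-α-pinene-derived Ipc groups direct attack to the Si face of the aldehyde (C1′ = R, about 90% ee expected, raised by recrystallisation).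

Step 6
Reactants: 12 6-[(1R,2R)-1-hydroxy-2-(methoxymethoxy)-3-methylbut-3-en-1-yl]-7-methoxy-2H-chromen-2-one
Product: 13 (1R,2R)-1-(7-methoxy-2-oxo-2H-chromen-6-yl)-2-(methoxymethoxy)-3-methylbut-3-en-1-yl 3-methylbutanoate
Conditions: (iBuCO)2O (1.5 eq), Et3N (2 eq), DMAP (0.1 eq), CH2Cl2, 0 °C → rt
Reagents that add atoms: 3-methylbutanoic anhydride, CC(C)CC(=O)OC(=O)CC(C)C
Why: DMAP-catalysed O-acylation of the only free hydroxyl puts the isovalerate on the benzylic oxygen with retention at C1′, since no bond to a stereocentre is broken.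

Step 7
Reactants: 13 (1R,2R)-1-(7-methoxy-2-oxo-2H-chromen-6-yl)-2-(methoxymethoxy)-3-methylbut-3-en-1-yl 3-methylbutanoate
Product: 15 (1R,2R)-2-hydroxy-1-(7-methoxy-2-oxo-2H-chromen-6-yl)-3-methylbut-3-en-1-yl 3-methylbutanoate, via bipyridinium salt 14 (not isolated)
Conditions: TMSOTf (2 eq), 2,2′-bipyridyl (3 eq), CH2Cl2, 0 °C → rt; then H2O, rt
Reagents that add atoms: none
Why: Fujioka MOM cleavage (silyl-triflate-induced acetal exchange to the N-(alkoxymethyl)bipyridinium salt, then hydrolysis) runs without free protic acid, so the benzylic ester is not ionised and the C2′–O bond is never broken (retention).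

Step 8
Reactants: 15 (1R,2R)-2-hydroxy-1-(7-methoxy-2-oxo-2H-chromen-6-yl)-3-methylbut-3-en-1-yl 3-methylbutanoate
Product: 17 (1R,2S)-2,3-dihydroxy-1-(7-methoxy-2-oxo-2H-chromen-6-yl)-3-methylbutyl 3-methylbutanoate, via hydroperoxide 16 (not isolated)
Conditions: Co(acac)2 (20 mol%), PhSiH3 (2.5 eq), O2 (1 atm), THF/iPrOH, rt; then aq. Na2S2O3
Reagents that add atoms: dioxygen, O=O
Why: Mukaiyama hydration (cobalt hydride hydrogen-atom transfer, O2 capture of the tertiary radical, reduction of the peroxide) adds water in the Markovnikov sense to the electron-rich 1,1-disubstituted alkene in preference to the electron-poor conjugated coumarin C3=C4 bond, creates no new stereocentre and leaves C1′ and C2′ untouched (the C2′ descriptor changes from R to S only because C3′ gains priority).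

**Compound list**

1 | 2-hydroxy-4-methoxybenzaldehyde | COc1ccc(C=O)c(O)c1 | starting material
2 | 5-bromo-2-hydroxy-4-methoxybenzaldehyde | COc1cc(O)c(C=O)cc1Br | intermediate
3 | ethyl (2Z)-3-(5-bromo-2-hydroxy-4-methoxyphenyl)prop-2-enoate (formed with its E isomer, which equilibrates at the reaction temperature) | CCOC(=O)/C=C\c1cc(Br)c(OC)cc1O | intermediate
4 | 6-bromo-7-methoxy-2H-chromen-2-one | COc1cc2oc(=O)ccc2cc1Br | intermediate
5 | 7-methoxy-2-oxo-2H-chromene-6-carbaldehyde | COc1cc2oc(=O)ccc2cc1C=O | intermediate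
6 | 2-methylprop-2-en-1-ol (methallyl alcohol) | C=C(C)CO | starting material
7 | 3-(methoxymethoxy)-2-methylprop-1-ene | C=C(C)COCOC | intermediate
8 | [1-(methoxymethoxy)-2-methylallyl]lithium (chelated, Z-configured allyl anion) | C=C(C)C([Li])OCOC | intermediate
9 | lithium [(2Z)-3-(methoxymethoxy)-2-methylprop-2-en-1-yl](methoxy)bis(isopinocampheyl)borate, Ipc from (+)-α-pinene | [Li+].COCO/C=C(C)\C[B-](OC)([C@@H]1C[C@@H]2C[C@H]([C@H]1C)C2(C)C)[C@@H]1C[C@@H]2C[C@H]([C@H]1C)C2(C)C | intermediate
10 | [(2Z)-3-(methoxymethoxy)-2-methylprop-2-en-1-yl]bis(isopinocampheyl)borane, Ipc from (+)-α-pinene | COCO/C=C(C)\CB([C@@H]1C[C@@H]2C[C@H]([C@H]1C)C2(C)C)[C@@H]1C[C@@H]2C[C@H]([C@H]1C)C2(C)C | intermediate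
11 | (1R,2R)-1-(7-methoxy-2-oxo-2H-chromen-6-yl)-2-(methoxymethoxy)-3-methylbut-3-en-1-yl bis(isopinocampheyl)borinate | COc1cc2oc(=O)ccc2cc1[C@@H](OB([C@@H]1C[C@@H]2C[C@H]([C@H]1C)C2(C)C)[C@@H]1C[C@@H]2C[C@H]([C@H]1C)C2(C)C)[C@H](OCOC)C(C)=C | intermediate
12 | 6-[(1R,2R)-1-hydroxy-2-(methoxymethoxy)-3-methylbut-3-en-1-yl]-7-methoxy-2H-chromen-2-one | COc1cc2oc(=O)ccc2cc1[C@@H](O)[C@H](OCOC)C(C)=C | intermediate
13 | (1R,2R)-1-(7-methoxy-2-oxo-2H-chromen-6-yl)-2-(methoxymethoxy)-3-methylbut-3-en-1-yl 3-methylbutanoate | COc1cc2oc(=O)ccc2cc1[C@@H](OC(=O)CC(C)C)[C@H](OCOC)C(C)=C | intermediate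
14 | 1-({[(1R,2R)-1-(7-methoxy-2-oxo-2H-chromen-6-yl)-3-methyl-1-(3-methylbutanoyloxy)but-3-en-2-yl]oxy}methyl)-2,2′-bipyridin-1-ium triflate | COc1cc2oc(=O)ccc2cc1[C@@H](OC(=O)CC(C)C)[C@H](OC[n+]1ccccc1-c1ccccn1)C(C)=C.[O-]S(=O)(=O)C(F)(F)F | intermediate
15 | (1R,2R)-2-hydroxy-1-(7-methoxy-2-oxo-2H-chromen-6-yl)-3-methylbut-3-en-1-yl 3-methylbutanoate | COc1cc2oc(=O)ccc2cc1[C@@H](OC(=O)CC(C)C)[C@H](O)C(C)=C | intermediate
16 | (1R,2S)-3-hydroperoxy-2-hydroxy-1-(7-methoxy-2-oxo-2H-chromen-6-yl)-3-methylbutyl 3-methylbutanoate | COc1cc2oc(=O)ccc2cc1[C@@H](OC(=O)CC(C)C)[C@H](O)C(C)(C)OO | intermediate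
17 | (1R,2S)-2,3-dihydroxy-1-(7-methoxy-2-oxo-2H-chromen-6-yl)-3-methylbutyl 3-methylbutanoate | COc1cc2oc(=O)ccc2cc1[C@@H](OC(=O)CC(C)C)[C@H](O)C(C)(C)O | target

**Step count**

Total steps: 8. Longest linear sequence: 7 (steps 1, 2, 3, 5, 6, 7, 8); step 4 is a one-step side branch.

**Steps most likely to fail, with fallbacks**

Step 5 is the largest risk. The 2-methyl reagent is an extrapolation of Brown's reagent, lithiation of 7 could partly occur at the allylic methyl group, and the ee with the extra methyl group is not known. The fallback replaces stoichiometric reagent control by catalyst control with an isolable reagent. It sets out from 7 (through 8) and 5. The anion 8 is quenched with 2-isopropoxy-4,4,5,5-tetramethyl-1,3,2-dioxaborolane to give the distillable boronate 2-[(2Z)-3-(methoxymethoxy)-2-methylprop-2-en-1-yl]-4,4,5,5-tetramethyl-1,3,2-dioxaborolane F1, whose regio- and Z-purity can be checked before use. F1 is then added to 5 under chiral phosphoric acid catalysis ((S)-TRIP, 5 mol%, toluene, −30 °C; enantiomer chosen for Si-face addition by analogy with allyl-Bpin and benzaldehyde). This gives the boronic ester 2-{[(1R,2R)-1-(7-methoxy-2-oxo-2H-chromen-6-yl)-2-(methoxymethoxy)-3-methylbut-3-en-1-yl]oxy}-4,4,5,5-tetramethyl-1,3,2-dioxaborolane F2, which is hydrolysed on work-up. The fallback comes back to the route at 12.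

Step 7 may fail if the Lewis acid ionises the electron-rich benzylic ester or triggers an acyl shift. The fallback changes the order of events and sets out from 12. The acetal is cleaved before any ester is present (cat. HCl, MeOH, 40 °C) to give the diol 6-[(1R,2R)-1,2-dihydroxy-3-methylbut-3-en-1-yl]-7-methoxy-2H-chromen-2-one F3. Its isopropenyl group is hydrated under the step 8 conditions to the triol 7-methoxy-6-[(1R,2S)-1,2,3-trihydroxy-3-methylbutyl]-2H-chromen-2-one F4. F4 is acylated at the benzylic hydroxyl with isovaleric anhydride (1.05 eq, 2,4,6-collidine, cat. DMAP, CH2Cl2, −40 °C). Selectivity rests on sterics: the C2′ hydroxyl sits next to the quaternary carbinol carbon and the tertiary hydroxyl is inert. The fallback comes back to the route at 17.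

Step 8 may fail if hydrogen-atom transfer also reduces or hydrates the coumarin C3=C4 bond. The fallback is ionic and sets out from 15. Markovnikov oxymercuration (Hg(OAc)2, THF/H2O, 0 °C), to which the electron-poor coumarin alkene is inert, gives the organomercurial acetoxy[(3S,4R)-2,3-dihydroxy-4-(7-methoxy-2-oxo-2H-chromen-6-yl)-2-methyl-4-(3-methylbutanoyloxy)butyl]mercury F5 as a mixture of C2 epimers. Reductive demercuration (NaBH4, pH 7–8 buffer, 0 °C, minutes) removes that centre. The fallback comes back to the route at 17.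

**Further compounds**

F1 | step 5 | 2-[(2Z)-3-(methoxymethoxy)-2-methylprop-2-en-1-yl]-4,4,5,5-tetramethyl-1,3,2-dioxaborolane | COCO/C=C(C)\CB1OC(C)(C)C(C)(C)O1
F2 | step 5 | 2-{[(1R,2R)-1-(7-methoxy-2-oxo-2H-chromen-6-yl)-2-(methoxymethoxy)-3-methylbut-3-en-1-yl]oxy}-4,4,5,5-tetramethyl-1,3,2-dioxaborolane | COc1cc2oc(=O)ccc2cc1[C@@H](OB1OC(C)(C)C(C)(C)O1)[C@H](OCOC)C(C)=C
F3 | step 7 | 6-[(1R,2R)-1,2-dihydroxy-3-methylbut-3-en-1-yl]-7-methoxy-2H-chromen-2-one | COc1cc2oc(=O)ccc2cc1[C@@H](O)[C@H](O)C(C)=C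
F4 | step 7 | 7-methoxy-6-[(1R,2S)-1,2,3-trihydroxy-3-methylbutyl]-2H-chromen-2-one | COc1cc2oc(=O)ccc2cc1[C@@H](O)[C@H](O)C(C)(C)O
F5 | step 8 | acetoxy[(3S,4R)-2,3-dihydroxy-4-(7-methoxy-2-oxo-2H-chromen-6-yl)-2-methyl-4-(3-methylbutanoyloxy)butyl]mercury (C2 epimers) | COc1cc2oc(=O)ccc2cc1[C@@H](OC(=O)CC(C)C)[C@H](O)C(C)(O)C[Hg]OC(C)=O
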